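The synthesis rests on cutting the biaryl axis between C5 of the tetrahydroisoquinoline benzo ring and C8' of the naphthalene. A palladium-catalysed Negishi coupling joins the finished (1R,3S)-5-bromo-6,8-dimethoxy-1,2,3-trimethyltetrahydroisoquinoline to the naphthylzinc chloride generated in the flask from 5-bromo-1,8-dimethoxy-3-methylnaphthalene, so the last operation delivers the complete skeleton with both stereocentres, the N-methyl group and all four methyl ethers in place. The step exploits two features: C5 is para to the C8 methoxy and ortho to the C6 methoxy group, which allows regioselective bromination, and C8' is para to the C5' methoxy group, where a bromine first blocks and steers the naphthalene ring closure and then serves as the metalation handle.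

Key step: step 11

Assumption: the structure as drawn fixes only C1 (R) and C3 (S, methyl groups cis) and leaves the hindered C5–C8' axis undefined. The route therefore controls the two stereocentres and not the axis; if rotation is slow, the two rotamers, both of which answer to the drawn structure, would be separated by chromatography.

Remark on locants: the naphthalene is numbered with primes as in the target (C2' methyl, C4' and C5' methoxy, C8' the coupling carbon); C8' is C5 in the systematic names of compounds 14–16.

Step 1
Reactants: 1 3,5-dimethoxyphenylmagnesium chloride (THF solution); 2 tert-butyl (S)-2-methylaziridine-1-carboxylate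
Product: 3 tert-butyl (S)-[1-(3,5-dimethoxyphenyl)propan-2-yl]carbamate
Conditions: CuBr·SMe2 (10 mol %), THF, −30 °C → 0 °C; aq. NH4Cl
Reagents that add atoms: none
Why: Copper-catalysed SN2 ring opening of the N-Boc aziridine by the aryl Grignard reagent should occur at the unsubstituted CH2 carbon, so the stereocentre of 2 is not touched and is carried into 3 as (S).

Step 2
Reactants: 3 tert-butyl (S)-[1-(3,5-dimethoxyphenyl)propan-2-yl]carbamate
Product: 5 (S)-N-[1-(3,5-dimethoxyphenyl)propan-2-yl]acetamide, via amine hydrochloride 4 (not isolated)
Conditions: HCl (4 M in dioxane), rt, evaporate; then Ac2O, aq. NaOH, CH2Cl2, 0 °C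
Reagents that add atoms: acetic anhydride CC(=O)OC(C)=O
Why: Acidolytic Boc cleavage followed by Schotten–Baumann N-acetylation of the liberated primary amine are routine reactions that leave the stereocentre untouched.

Step 3
Reactants: 5 (S)-N-[1-(3,5-dimethoxyphenyl)propan-2-yl]acetamide
Product: 6 (S)-6,8-dimethoxy-1,3-dimethyl-3,4-dihydroisoquinoline
Conditions: POCl3, MeCN, reflux; then aq. NaOH
Reagents that add atoms: none
Why: Bischler–Napieralski cyclodehydration, in which the activated amide attacks the ring carbon ortho to the side chain (para to one methoxy group, ortho to the other, and equivalent to its mirror position), so a single 6,8-dimethoxy dihydroisoquinoline should form.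

Step 4
Reactants: 6 (S)-6,8-dimethoxy-1,3-dimethyl-3,4-dihydroisoquinoline
Product: 7 (1R,3S)-6,8-dimethoxy-1,3-dimethyl-1,2,3,4-tetrahydroisoquinoline
Conditions: NaBH4, MeOH, 0 °C
Reagents that add atoms: none
Why: Hydride reduction of the cyclic imine, where axial attack of borohydride on the half-chair with the C3 methyl group pseudo-equatorial should place the new C1 hydrogen cis to the C3 hydrogen, giving the cis-1,3-dimethyl (1R,3S) amine under control of the C3 centre.

Step 5
Reactants: 7 (1R,3S)-6,8-dimethoxy-1,3-dimethyl-1,2,3,4-tetrahydroisoquinoline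
Product: 8 (1R,3S)-6,8-dimethoxy-1,2,3-trimethyl-1,2,3,4-tetrahydroisoquinoline
Conditions: aq. HCHO, NaBH(OAc)3, ClCH2CH2Cl, rt
Reagents that add atoms: formaldehyde C=O
Why: Reductive amination (iminium formation with formaldehyde, then hydride transfer from NaBH(OAc)3) methylates the secondary amine without affecting C1 or C3.

Step 6
Reactants: 8 (1R,3S)-6,8-dimethoxy-1,2,3-trimethyl-1,2,3,4-tetrahydroisoquinoline
Product: 9 (1R,3S)-5-bromo-6,8-dimethoxy-1,2,3-trimethyl-1,2,3,4-tetrahydroisoquinoline
Conditions: NBS (1.0 equiv), TFA, CH2Cl2, −20 °C → 0 °C; aq. NaHCO3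
Reagents that add atoms: N-bromosuccinimide O=C1CCC(=O)N1Br
Why: Electrophilic aromatic bromination of the ammonium salt, in which C5 (para to the C8 methoxy, ortho to the C6 methoxy group) should react in preference to C7 (flanked by two methoxy groups), while protonation shields the amine and its neighbouring C–H bonds from oxidation.

Step 7
Reactants: 10 1-(3-methoxyphenyl)propan-2-one
Product: 11 1-(2-bromo-5-methoxyphenyl)propan-2-one
Conditions: NBS, MeCN, 0 °C → rt
Reagents that add atoms: N-bromosuccinimide O=C1CCC(=O)N1Br
Why: Electrophilic aromatic bromination with NBS in acetonitrile should take the position para to the methoxy group, which is the ring carbon ortho to the acetonyl chain.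

Step 8
Reactants: 11 1-(2-bromo-5-methoxyphenyl)propan-2-one
Product: 13 4-(2-bromo-5-methoxyphenyl)-3-methylbut-2-enoic acid (mixture of alkene isomers), via ethyl ester 12 (not isolated)
Conditions: (EtO)2P(O)CH2CO2Et, NaH, THF, 0 °C → rt; then LiOH, H2O/MeOH, 50 °C; aq. HCl
Reagents that add atoms: triethyl phosphonoacetate CCOC(=O)CP(=O)(OCC)OCC; lithium hydroxide [Li+].[OH-]
Why: Horner–Wadsworth–Emmons olefination of the ketone followed by ester saponification, where the alkene geometry (and any migration of the double bond towards the arene) does not matter because all isomers converge in step 9.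

Step 9
Reactants: 13 4-(2-bromo-5-methoxyphenyl)-3-methylbut-2-enoic acid
Product: 14 5-bromo-8-methoxy-3-methylnaphthalen-1-yl acetate
Conditions: Ac2O, NaOAc, reflux
Reagents that add atoms: acetic anhydride CC(=O)OC(C)=O
Why: Cyclodehydration of the arylbutenoic acid through its mixed anhydride and the derived dienylketene (6π electrocyclisation, equivalent to an intramolecular Friedel–Crafts acylation) can close only at the one free ortho carbon because bromine blocks the other, and the naphthol formed is acetylated in the flask.

Step 10
Reactants: 14 5-bromo-8-methoxy-3-methylnaphthalen-1-yl acetate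
Product: 16 5-bromo-1,8-dimethoxy-3-methylnaphthalene, via naphthol 15 (not isolated)
Conditions: K2CO3, MeOH, rt, evaporate; then MeI, K2CO3, DMF, rt
Reagents that add atoms: iodomethane CI
Why: Base-catalysed methanolysis of the aryl acetate followed by Williamson O-methylation of the naphtholate.

Step 11
Reactants: 16 5-bromo-1,8-dimethoxy-3-methylnaphthalene; 9 (1R,3S)-5-bromo-6,8-dimethoxy-1,2,3-trimethyl-1,2,3,4-tetrahydroisoquinoline
Product: 19 (1R,3S)-5-(4,5-dimethoxy-7-methylnaphthalen-1-yl)-6,8-dimethoxy-1,2,3-trimethyl-1,2,3,4-tetrahydroisoquinoline (target), via aryllithium 17 (not isolated), via arylzinc chloride 18 (not isolated)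
Conditions: 16 (1.3 equiv), n-BuLi, THF, −78 °C; ZnCl2, −78 °C → rt; then 9, Pd2(dba)3 (2 mol %), RuPhos (8 mol %), THF, 65 °C
Reagents that add atoms: none
Why: Bromine–lithium exchange on 16 and transmetalation to ZnCl2 give arylzinc 18; zerovalent palladium carrying the bulky dialkylbiarylphosphine inserts into the C5–Br bond of 9, the naphthyl group passes from zinc to palladium, and reductive elimination forms the C5–C8' bond. The closest known reaction type is the Negishi coupling to tri- and tetra-ortho-substituted biaryls with Pd/RuPhos, and palladium-catalysed couplings of 5-halogenated tetrahydroisoquinolines with naphthyl metal reagents are a known reaction class. No ring is closed and no stereocentre is created: C1 and C3 lie away from the reacting carbons and meet neither strong base nor acid, so (1R,3S) is carried through unchanged, whereas the new hindered axis is formed without control, as stated in the assumption. The step needs cross-coupling to outrun homocoupling and protodemetalation, which is secured by preforming the organozinc stoichiometrically at low temperature before 9 and the catalyst are added, and by each partner carrying its single reactive carbon–metal or carbon–bromine bond exactly at the carbon to be joined. The tertiary amine and the aryl methyl ethers are inert to the organozinc, so no protecting group is needed.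

Compound list
1 | 3,5-dimethoxyphenylmagnesium chloride | COc1cc(OC)cc([Mg]Cl)c1 | starting material
2 | tert-butyl (S)-2-methylaziridine-1-carboxylate | C[C@H]1CN1C(=O)OC(C)(C)C | starting material
3 | tert-butyl (S)-[1-(3,5-dimethoxyphenyl)propan-2-yl]carbamate | C[C@@H](Cc1cc(OC)cc(OC)c1)NC(=O)OC(C)(C)C | intermediate
4 | (S)-1-(3,5-dimethoxyphenyl)propan-2-amine hydrochloride (not isolated) | C[C@H]([NH3+])Cc1cc(OC)cc(OC)c1.[Cl-] | intermediate
5 | (S)-N-[1-(3,5-dimethoxyphenyl)propan-2-yl]acetamide | CC(=O)N[C@@H](C)Cc1cc(OC)cc(OC)c1 | intermediate
6 | (S)-6,8-dimethoxy-1,3-dimethyl-3,4-dihydroisoquinoline | CC1=N[C@@H](C)Cc2cc(OC)cc(OC)c12 | intermediate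
7 | (1R,3S)-6,8-dimethoxy-1,3-dimethyl-1,2,3,4-tetrahydroisoquinoline | C[C@H]1N[C@@H](C)Cc2cc(OC)cc(OC)c12 | intermediate
8 | (1R,3S)-6,8-dimethoxy-1,2,3-trimethyl-1,2,3,4-tetrahydroisoquinoline | C[C@H]1N(C)[C@@H](C)Cc2cc(OC)cc(OC)c12 | intermediate
9 | (1R,3S)-5-bromo-6,8-dimethoxy-1,2,3-trimethyl-1,2,3,4-tetrahydroisoquinoline | C[C@H]1N(C)[C@@H](C)Cc2c(Br)c(OC)cc(OC)c12 | intermediate
10 | 1-(3-methoxyphenyl)propan-2-one | CC(=O)Cc1cccc(OC)c1 | starting material
11 | 1-(2-bromo-5-methoxyphenyl)propan-2-one | CC(=O)Cc1cc(OC)ccc1Br | intermediate
12 | ethyl 4-(2-bromo-5-methoxyphenyl)-3-methylbut-2-enoate (mixture of alkene isomers, not isolated) | CCOC(=O)C=C(C)Cc1cc(OC)ccc1Br | intermediate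
13 | 4-(2-bromo-5-methoxyphenyl)-3-methylbut-2-enoic acid (mixture of alkene isomers) | OC(=O)C=C(C)Cc1cc(OC)ccc1Br | intermediate
14 | 5-bromo-8-methoxy-3-methylnaphthalen-1-yl acetate | CC(=O)Oc1cc(C)cc2c(Br)ccc(OC)c12 | intermediate
15 | 5-bromo-8-methoxy-3-methylnaphthalen-1-ol (as potassium naphtholate, not isolated) | Oc1cc(C)cc2c(Br)ccc(OC)c12 | intermediate
16 | 5-bromo-1,8-dimethoxy-3-methylnaphthalene | COc1cc(C)cc2c(Br)ccc(OC)c12 | intermediate
17 | (4,5-dimethoxy-7-methylnaphthalen-1-yl)lithium (not isolated) | [Li]c1ccc(OC)c2c(OC)cc(C)cc12 | intermediate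
18 | (4,5-dimethoxy-7-methylnaphthalen-1-yl)zinc chloride (not isolated) | Cl[Zn]c1ccc(OC)c2c(OC)cc(C)cc12 | intermediate
19 | (1R,3S)-5-(4,5-dimethoxy-7-methylnaphthalen-1-yl)-6,8-dimethoxy-1,2,3-trimethyl-1,2,3,4-tetrahydroisoquinoline | COc1cc(OC)c2c(c1-c1ccc(OC)c3c(OC)cc(C)cc13)C[C@H](C)N(C)[C@@H]2C | target

Total step count: 11 (isoquinoline branch steps 1–6, naphthalene branch steps 7–10, coupling step 11).
Longest linear sequence: 7 steps (steps 1–6, then step 11).

Steps most likely to fail

Step 11. Transmetalation and reductive elimination at the doubly ortho-substituted C5 may be slow, so that the arylzinc is lost to protonation or homocoupling and 9 to hydrodebromination. The fallback sets out from 16 and replaces the moisture-sensitive organozinc by an isolable boron nucleophile. Miyaura borylation of 16 (B2pin2, PdCl2(dppf), KOAc, dioxane, 90 °C) should give 2-(4,5-dimethoxy-7-methylnaphthalen-1-yl)-4,4,5,5-tetramethyl-1,3,2-dioxaborolane F1, which can be purified. Suzuki–Miyaura coupling of F1 with 9 under aqueous base (Pd(OAc)2, SPhos, K3PO4, toluene/H2O, 100 °C) comes back to the route at 19.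

Step 6. Bromination of the very electron-rich ring may run on to C7, and the tertiary amine may be oxidised at its neighbouring C–H bonds if protonation is incomplete. The fallback sets out from 5 and installs the bromine on the neutral amide before the nitrogen ring exists. NBS in MeCN at 0 °C should brominate para to one methoxy group and ortho to the side chain to give (S)-N-[1-(2-bromo-3,5-dimethoxyphenyl)propan-2-yl]acetamide F2. Bischler–Napieralski cyclisation (POCl3, MeCN, reflux) can then close only at the remaining free ortho carbon and should give (S)-5-bromo-6,8-dimethoxy-1,3-dimethyl-3,4-dihydroisoquinoline F3. Reduction with NaBH4 in MeOH, with the same cis selectivity as in step 4, should give (1R,3S)-5-bromo-6,8-dimethoxy-1,3-dimethyl-1,2,3,4-tetrahydroisoquinoline F4. Reductive methylation as in step 5 (aq. HCHO, NaBH(OAc)3) comes back to the route at 9.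

Step 8. The benzylic ketone may be enolised by the phosphonate anion, leading to aldol self-condensation and incomplete olefination. The fallback sets out from 11 and forms the same carbon–carbon bond with a weakly basic zinc enolate. A Reformatsky reaction (Zn, ethyl bromoacetate, THF, reflux) should give racemic ethyl 4-(2-bromo-5-methoxyphenyl)-3-hydroxy-3-methylbutanoate F5. Acid-catalysed dehydration of F5 (TsOH, toluene, reflux) comes back to the route at ester 12, which is saponified as in the second stage of step 8.

Further compounds
F1 | step 11 | 2-(4,5-dimethoxy-7-methylnaphthalen-1-yl)-4,4,5,5-tetramethyl-1,3,2-dioxaborolane | COc1cc(C)cc2c(B3OC(C)(C)C(C)(C)O3)ccc(OC)c12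
F2 | step 6 | (S)-N-[1-(2-bromo-3,5-dimethoxyphenyl)propan-2-yl]acetamide | CC(=O)N[C@@H](C)Cc1cc(OC)cc(OC)c1Br
F3 | step 6 | (S)-5-bromo-6,8-dimethoxy-1,3-dimethyl-3,4-dihydroisoquinoline | CC1=N[C@@H](C)Cc2c(Br)c(OC)cc(OC)c12
F4 | step 6 | (1R,3S)-5-bromo-6,8-dimethoxy-1,3-dimethyl-1,2,3,4-tetrahydroisoquinoline | C[C@H]1N[C@@H](C)Cc2c(Br)c(OC)cc(OC)c12
F5 | step 8 | ethyl 4-(2-bromo-5-methoxyphenyl)-3-hydroxy-3-methylbutanoate (racemic) | CCOC(=O)CC(C)(O)Cc1cc(OC)ccc1Br
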